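**Strategy.** Ring B is disconnected at C6–C7 (labdane numbering), and the C8 methylene is retraced to a ketone. The C7 radical next to that ketone closes ring B by 6-endo attack on an exocyclic C5=C6 methylene of a monocyclic ring A; hydrogen transfer to the resulting C5 radical, opposite the angular C10 methyl, gives the trans ring fusion in the same operation. The precursor is a chloromethyl ketone hung on the C10 quaternary centre, which comes from a CBS reduction and a chirality-transferring Ireland–Claisen rearrangement; a formaldehyde ene reaction installs C19 and the exocyclic methylene. C9 is then equilibrated and C4 methylated on the rigid trans-decalin.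

Key step: step 6

Remark: labdane numbering is used for all intermediates (ring A: C1–C5 and C10; ring B: C5–C10; C17 on C8; C18 and C19 on C4; C20 on C10), and compounds 1, 3 and 20 are taken as purchasable.

Step 1
Reactants: 1 2,3-dimethylcyclohex-2-en-1-one
Product: 2 (R)-2,3-dimethylcyclohex-2-en-1-ol
Conditions: (S)-1-methyl-3,3-diphenyltetrahydro-1H,3H-pyrrolo[1,2-c][1,3,2]oxazaborole [(S)-Me-CBS, cat.], BH3·SMe2, THF, −20 °C
Reagents that add atoms: none
Why: Corey–Bakshi–Shibata reduction: the catalyst should distinguish the alkenyl flank (large) from the CH2 flank (small) of the ketone and deliver hydride to give the (R)-carbinol, a temporary stereocentre that later dictates the face of C10.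

Step 2
Reactants: 2 (R)-2,3-dimethylcyclohex-2-en-1-ol; 3 hex-5-ynoic acid
Product: 4 (R)-2,3-dimethylcyclohex-2-en-1-yl hex-5-ynoate
Conditions: DCC, DMAP (cat.), CH2Cl2, 0 °C to rt
Reagents that add atoms: none
Why: Steglich esterification (carbodiimide activation with DMAP acyl transfer) acylates the allylic alcohol with retention and without ionising the C–O bond.

Step 3
Reactants: 4 (R)-2,3-dimethylcyclohex-2-en-1-yl hex-5-ynoate
Product: 8 methyl 2-[(1R)-1,2-dimethylcyclohex-2-en-1-yl]-6-(trimethylsilyl)hex-5-ynoate (epimers at C9), via silyl ketene acetal 5 (not isolated), via silyl ester 6 (not isolated), via carboxylic acid 7 (not isolated)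
Conditions: LiN(i-Pr)2 (LDA, 2.5 equiv), Me3SiCl (3.5 equiv), THF, −78 °C then 65 °C; 1 M HCl; Me3SiCHN2, MeOH/PhMe, rt
Reagents that add atoms: chlorotrimethylsilane, C[Si](C)(C)Cl; trimethylsilyldiazomethane, C[Si](C)(C)C=[N+]=[N-]
Why: Ireland–Claisen rearrangement: the [3,3] shift of the silyl ketene acetal is suprafacial on the ring, so the C9–C10 bond should form on the face that carried the C–O bond and the carbinol chirality is relayed to the quaternary C10 while the alkene moves to C4=C5; the acetylide is C-silylated in the same pot and the C9 epimer mixture is corrected in step 7.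

Step 4
Reactants: 8 methyl 2-[(1R)-1,2-dimethylcyclohex-2-en-1-yl]-6-(trimethylsilyl)hex-5-ynoate
Product: 9 methyl 2-[(1R)-3-(hydroxymethyl)-1-methyl-2-methylidenecyclohexyl]-6-(trimethylsilyl)hex-5-ynoate (epimers at C4 and C9)
Conditions: Me2AlCl, (CH2O)n, CH2Cl2, 0 °C to rt
Reagents that add atoms: formaldehyde (from paraformaldehyde), C=O
Why: Lewis acid-promoted carbonyl-ene reaction of formaldehyde (Snider conditions): attack at the less substituted alkene carbon C4 and hydrogen loss from the C6 methyl, the only allylic hydrogens next to C5 because C10 is quaternary, should give the C19 hydroxymethyl group and the exocyclic C5=C6 alkene, mainly anti to the bulky C10 side arm, the C4 configuration being erased in step 10.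

Step 5
Reactants: 9 methyl 2-[(1R)-3-(hydroxymethyl)-1-methyl-2-methylidenecyclohexyl]-6-(trimethylsilyl)hex-5-ynoate
Product: 10 1-chloro-3-[(1R)-3-(hydroxymethyl)-1-methyl-2-methylidenecyclohexyl]-7-(trimethylsilyl)hept-6-yn-2-one
Conditions: ICH2Cl, MeLi·LiBr, THF, −78 °C; aq. NH4Cl
Reagents that add atoms: chloroiodomethane, ClCI
Why: Ester homologation with chloromethyllithium generated by iodine–lithium exchange (Kowalski/Barluenga-type acyl substitution): the tetrahedral adduct survives at −78 °C and collapses to the α-chloroketone only on work-up, while the C19 hydroxyl is masked as its lithium alkoxide and the silylalkyne is inert.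

Step 6
Reactants: 10 1-chloro-3-[(1R)-3-(hydroxymethyl)-1-methyl-2-methylidenecyclohexyl]-7-(trimethylsilyl)hept-6-yn-2-one
Product: 11 19-hydroxy-14-(trimethylsilyl)-15,16,17,18-tetranorlabd-13-yn-8-one (5α-H, 10β-methyl; epimers at C4 and C9)
Conditions: (Me3Si)3SiH (syringe pump), AIBN (cat.), PhH, high dilution, 80 °C
Reagents that add atoms: none
Why: The silyl radical abstracts chlorine from 10 to give the electrophilic C7 radical next to the C8 carbonyl, which adds to the unsubstituted terminus C6 of the electron-rich exocyclic C5=C6 alkene and so forms the C6–C7 bond; the tertiary C5 radical then takes a hydrogen atom from the silane. The closest known reaction type is the stannane- or silane-mediated cyclization of α-halo ketones, in which 2-oxohex-5-enyl radicals with a substituent on the inner alkene carbon close in the 6-endo mode. Ring B is closed 6-endo-trig; the 5-exo alternative would need attack on C5, which is fully substituted and flanked by C4 and the quaternary C10. The new stereocentre C5 is set in the hydrogen transfer: the bulky silane should approach the α face, away from the axial C10 methyl and the C4 hydroxymethyl group of the major epimer, which gives the trans ring fusion. The step needs cyclization to outrun direct reduction of the C7 radical, and slow addition of the poor hydrogen donor (Me3Si)3SiH at high dilution should secure this.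

Step 7
Reactants: 11 19-hydroxy-14-(trimethylsilyl)-15,16,17,18-tetranorlabd-13-yn-8-one (C9 epimers)
Product: 12 19-hydroxy-14-(trimethylsilyl)-15,16,17,18-tetranorlabd-13-yn-8-one (5α-H, 9α-H, 10β-methyl; epimers at C4)
Conditions: DBU, PhMe, 80 °C
Reagents that add atoms: none
Why: Base-mediated enolisation of the C8 ketone (thermodynamic epimerisation) should move the C9 side chain into the equatorial position (9α-H) on the trans-decalone, and the amidine base leaves the alkynylsilane intact.

Step 8
Reactants: 12 19-hydroxy-14-(trimethylsilyl)-15,16,17,18-tetranorlabd-13-yn-8-one (9α-H)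
Product: 13 14-(trimethylsilyl)-15,16,18-trinorlabd-8(17)-en-13-yn-19-ol (epimers at C4)
Conditions: Ph3PCH3Br, n-BuLi, THF, 0 °C to 65 °C
Reagents that add atoms: methyltriphenylphosphonium bromide, C[P+](c1ccccc1)(c1ccccc1)c1ccccc1.[Br-]
Why: Wittig methylenation of the C8 ketone gives the exocyclic C8=C17 alkene; C9 already has the thermodynamic configuration, so reversible enolisation by the ylide does no harm, and the C19 alkoxide is tolerated.

Step 9
Reactants: 13 14-(trimethylsilyl)-15,16,18-trinorlabd-8(17)-en-13-yn-19-ol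
Product: 15 methyl 14-(trimethylsilyl)-15,16,18-trinorlabd-8(17)-en-13-yn-19-oate (epimers at C4), via carboxylic acid 14 (not isolated)
Conditions: CrO3, H2SO4, H2O, acetone, 0 °C; work-up; Me3SiCHN2, MeOH/PhMe, rt
Reagents that add atoms: water, O; trimethylsilyldiazomethane, C[Si](C)(C)C=[N+]=[N-]
Why: Jones oxidation takes the neopentyl-type primary alcohol through the aldehyde hydrate to the acid, and diazoalkane esterification of the hindered acid occurs at oxygen without touching C4; the 1,1-disubstituted alkene and the alkynylsilane should survive the short cold acidic treatment.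

Step 10
Reactants: 15 methyl 14-(trimethylsilyl)-15,16,18-trinorlabd-8(17)-en-13-yn-19-oate
Product: 17 methyl 15,16-dinorlabd-8(17)-en-13-yn-19-oate (4α-methyl, 4β-CO2Me, 5α-H, 9α-H, 10β-methyl), via silylalkyne ester 16 (not isolated)
Conditions: LiN(i-Pr)2 (LDA), THF/DMPU, −78 to 0 °C; MeI, −78 °C to rt; then K2CO3, MeOH, rt
Reagents that add atoms: iodomethane, CI
Why: Alkylation of the exocyclic ester enolate: both C4 epimers give the same enolate and iodomethane should approach from the equatorial α face, away from the axial C10 methyl, giving the 4α-methyl/4β-ester arrangement; methanolysis of the alkynyl C–Si bond with K2CO3/MeOH then frees the terminal alkyne.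

Step 11
Reactants: 17 methyl 15,16-dinorlabd-8(17)-en-13-yn-19-oate
Product: 19 methyl (13E)-15-hydroxylabda-8(17),13-dien-19-oate (methyl isocupressate), via alkenylalane 18 (not isolated)
Conditions: Me3Al, Cp2ZrCl2, CH2Cl2, 0 °C to rt; then (CH2O)n, 0 °C to rt; aq. HCl
Reagents that add atoms: trimethylaluminium, C[Al](C)C; formaldehyde (from paraformaldehyde), C=O
Why: Negishi zirconium-catalysed carboalumination: syn addition of Me–Al with methyl on the inner carbon sets the E geometry of C13=C14, and the alkenylalane is trapped by formaldehyde with retention; the axial neopentyl C19 ester should not react with Me3Al at room temperature.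

Step 12
Reactants: 19 methyl (13E)-15-hydroxylabda-8(17),13-dien-19-oate; 20 hexadecanoyl chloride (palmitoyl chloride)
Product: 21 methyl (13E)-15-(hexadecanoyloxy)labda-8(17),13-dien-19-oate (CNP0157008.1)
Conditions: pyridine, DMAP (cat.), CH2Cl2, 0 °C to rt
Reagents that add atoms: none
Why: Nucleophilic acyl substitution (DMAP-catalysed acylation) of the primary allylic alcohol with the acid chloride; pyridine takes up HCl so that the allylic ester and the exocyclic alkene are not exposed to acid.

**Compound list**

1 | 2,3-dimethylcyclohex-2-en-1-one | CC1=C(C)C(=O)CCC1 | starting material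
2 | (R)-2,3-dimethylcyclohex-2-en-1-ol | CC1=C(C)[C@H](O)CCC1 | intermediate
3 | hex-5-ynoic acid | C#CCCCC(=O)O | starting material
4 | (R)-2,3-dimethylcyclohex-2-en-1-yl hex-5-ynoate | CC1=C(C)[C@H](OC(=O)CCCC#C)CCC1 | intermediate
5 | O-trimethylsilyl ketene acetal of 4 with C-silylated alkyne | CC1=C(C)[C@H](OC(O[Si](C)(C)C)=CCCC#C[Si](C)(C)C)CCC1 | intermediate
6 | trimethylsilyl 2-[(1R)-1,2-dimethylcyclohex-2-en-1-yl]-6-(trimethylsilyl)hex-5-ynoate | C[Si](C)(C)OC(=O)C(CCC#C[Si](C)(C)C)[C@@]1(C)CCCC=C1C | intermediate
7 | 2-[(1R)-1,2-dimethylcyclohex-2-en-1-yl]-6-(trimethylsilyl)hex-5-ynoic acid | OC(=O)C(CCC#C[Si](C)(C)C)[C@@]1(C)CCCC=C1C | intermediate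
8 | methyl 2-[(1R)-1,2-dimethylcyclohex-2-en-1-yl]-6-(trimethylsilyl)hex-5-ynoate | COC(=O)C(CCC#C[Si](C)(C)C)[C@@]1(C)CCCC=C1C | intermediate
9 | methyl 2-[(1R)-3-(hydroxymethyl)-1-methyl-2-methylidenecyclohexyl]-6-(trimethylsilyl)hex-5-ynoate | COC(=O)C(CCC#C[Si](C)(C)C)[C@@]1(C)CCCC(CO)C1=C | intermediate
10 | 1-chloro-3-[(1R)-3-(hydroxymethyl)-1-methyl-2-methylidenecyclohexyl]-7-(trimethylsilyl)hept-6-yn-2-one | ClCC(=O)C(CCC#C[Si](C)(C)C)[C@@]1(C)CCCC(CO)C1=C | intermediate
11 | 19-hydroxy-14-(trimethylsilyl)-15,16,17,18-tetranorlabd-13-yn-8-one, 5α-H, 10β-methyl, epimers at C4 and C9 | O=C1CC[C@@H]2[C@](C)(CCCC2CO)C1CCC#C[Si](C)(C)C | intermediate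
12 | 19-hydroxy-14-(trimethylsilyl)-15,16,17,18-tetranorlabd-13-yn-8-one, 5α-H, 9α-H, 10β-methyl, epimers at C4 | O=C1CC[C@@H]2[C@](C)(CCCC2CO)[C@H]1CCC#C[Si](C)(C)C | intermediate
13 | 14-(trimethylsilyl)-15,16,18-trinorlabd-8(17)-en-13-yn-19-ol, epimers at C4 | C=C1CC[C@@H]2[C@](C)(CCCC2CO)[C@H]1CCC#C[Si](C)(C)C | intermediate
14 | 14-(trimethylsilyl)-15,16,18-trinorlabd-8(17)-en-13-yn-19-oic acid, epimers at C4 | C=C1CC[C@@H]2[C@](C)(CCCC2C(=O)O)[C@H]1CCC#C[Si](C)(C)C | intermediate
15 | methyl 14-(trimethylsilyl)-15,16,18-trinorlabd-8(17)-en-13-yn-19-oate, epimers at C4 | C=C1CC[C@@H]2[C@](C)(CCCC2C(=O)OC)[C@H]1CCC#C[Si](C)(C)C | intermediate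
16 | methyl 14-(trimethylsilyl)-15,16-dinorlabd-8(17)-en-13-yn-19-oate, 4α-methyl, 4β-ester | C=C1CC[C@@H]2[C@](C)(CCC[C@]2(C)C(=O)OC)[C@H]1CCC#C[Si](C)(C)C | intermediate
17 | methyl 15,16-dinorlabd-8(17)-en-13-yn-19-oate | C=C1CC[C@@H]2[C@](C)(CCC[C@]2(C)C(=O)OC)[C@H]1CCC#C | intermediate
18 | methyl (13E)-14-(dimethylalumanyl)-15-norlabda-8(17),13-dien-19-oate | C=C1CC[C@@H]2[C@](C)(CCC[C@]2(C)C(=O)OC)[C@H]1CC/C(C)=C/[Al](C)C | intermediate
19 | methyl (13E)-15-hydroxylabda-8(17),13-dien-19-oate (methyl isocupressate) | C=C1CC[C@@H]2[C@](C)(CCC[C@]2(C)C(=O)OC)[C@H]1CC/C(C)=C/CO | intermediate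
20 | hexadecanoyl chloride | CCCCCCCCCCCCCCCC(=O)Cl | starting material
21 | methyl (13E)-15-(hexadecanoyloxy)labda-8(17),13-dien-19-oate | C=C1CC[C@@H]2[C@](C)(CCC[C@]2(C)C(=O)OC)[C@H]1CC/C(C)=C/COC(=O)CCCCCCCCCCCCCCC | target

**Step count and risks**

Total steps: 12. Longest linear sequence: 12 steps (from 1; 3 and 20 are purchased).

Steps most likely to fail:

- **Step 6 (key step).** The C7 radical may take a hydrogen atom before it closes the ring, giving simple dechlorination, or the final hydrogen transfer to C5 may lose facial control. The fallback separates C–C bond formation from the hydride source. It sets out from 10: halide exchange (NaI, acetone) should give 1-iodo-3-[(1R)-3-(hydroxymethyl)-1-methyl-2-methylidenecyclohexyl]-7-(trimethylsilyl)hept-6-yn-2-one F1. Iodine-atom-transfer cyclization of F1 ((Bu3Sn)2 cat., sunlamp, PhH) should give the ring-closed tertiary iodide 5-iodo-19-hydroxy-14-(trimethylsilyl)-15,16,17,18-tetranorlabd-13-yn-8-one F2. Reduction of F2 with Bu3SnH/AIBN then returns to 11.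

- **Step 5.** The ester carbonyl lies between the tertiary C9 and the quaternary C10, so deprotonation at C9 or failure of the carbenoid to add may leave the ester unchanged. The fallback builds the chloroketone from the acid chloride and changes the order of events. It sets out from 7 (isolated after the acid work-up of step 3): (COCl)2 should give 2-[(1R)-1,2-dimethylcyclohex-2-en-1-yl]-6-(trimethylsilyl)hex-5-ynoyl chloride F3. Diazomethane should then give 1-diazo-3-[(1R)-1,2-dimethylcyclohex-2-en-1-yl]-7-(trimethylsilyl)hept-6-yn-2-one F4. HCl in dioxane should convert F4 into 1-chloro-3-[(1R)-1,2-dimethylcyclohex-2-en-1-yl]-7-(trimethylsilyl)hept-6-yn-2-one F5. The formaldehyde ene reaction of step 4, run on F5, returns to 10.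

- **Step 3.** The sigmatropic shift onto the fully substituted alkene terminus may be slow enough for the silyl ketene acetal to decompose (C-silylation, loss of ketene). The fallback forms the quaternary centre first and attaches the side chain afterwards. It sets out from 2: Johnson–Claisen rearrangement with trimethyl orthoacetate (propionic acid cat., 140 °C), with the same chirality transfer, should give methyl 2-[(1R)-1,2-dimethylcyclohex-2-en-1-yl]acetate F6. Enolate alkylation of F6 (LiN(i-Pr)2, HMPA, (4-iodobut-1-yn-1-yl)trimethylsilane) returns to 8.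

**Further compounds**

F1 | step 6 | 1-iodo-3-[(1R)-3-(hydroxymethyl)-1-methyl-2-methylidenecyclohexyl]-7-(trimethylsilyl)hept-6-yn-2-one | ICC(=O)C(CCC#C[Si](C)(C)C)[C@@]1(C)CCCC(CO)C1=C
F2 | step 6 | 5-iodo-19-hydroxy-14-(trimethylsilyl)-15,16,17,18-tetranorlabd-13-yn-8-one | O=C1CCC2(I)[C@](C)(CCCC2CO)C1CCC#C[Si](C)(C)C
F3 | step 5 | 2-[(1R)-1,2-dimethylcyclohex-2-en-1-yl]-6-(trimethylsilyl)hex-5-ynoyl chloride | ClC(=O)C(CCC#C[Si](C)(C)C)[C@@]1(C)CCCC=C1C
F4 | step 5 | 1-diazo-3-[(1R)-1,2-dimethylcyclohex-2-en-1-yl]-7-(trimethylsilyl)hept-6-yn-2-one | [N-]=[N+]=CC(=O)C(CCC#C[Si](C)(C)C)[C@@]1(C)CCCC=C1C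
F5 | step 5 | 1-chloro-3-[(1R)-1,2-dimethylcyclohex-2-en-1-yl]-7-(trimethylsilyl)hept-6-yn-2-one | ClCC(=O)C(CCC#C[Si](C)(C)C)[C@@]1(C)CCCC=C1C
F6 | step 3 | methyl 2-[(1R)-1,2-dimethylcyclohex-2-en-1-yl]acetate | COC(=O)C[C@@]1(C)CCCC=C1C
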